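The unbranched C26 chain is cut at the unactivated CH2–CH2 bond C17–C18 (C1 = ester carbonyl), sixteen methylenes from the only functional group, where no polar handle exists. Both carbons are generated as primary radicals, a union of like polarity. Mixed Kolbe electrolysis of decanoic acid and benzyl hydrogen octadecanedioate expels two CO2 and joins the nonyl and C17 ester halves in one operation, giving the target directly. The step exploits the all-methylene surroundings of C17 and C18 and the even carbon counts of cheap fatty acids (10 − 1 + 18 − 1 = 26). The ester and phenyl ring are spectators. The precursor is the half benzyl ester of the C18 diacid.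

Key step: step 2

Remark: the target has no stereocentre and no stereogenic double bond. It is achiral, so the route needs no stereocontrol.

Step 1
Reactants: 1 octadecanedioic acid; 2 benzyl formate
Product: 3 18-(benzyloxy)-18-oxooctadecanoic acid (benzyl hydrogen octadecanedioate)
Conditions: 2 (2 equiv), Dowex 50W-X2 (H+ form), n-octane, 100 °C; hot filtration, crystallisation from heptane
Reagents that add atoms: none
Why: Resin-catalysed selective monoesterification of a symmetrical dicarboxylic acid by ester interchange (acidolysis of benzyl formate): the polar diacid is held in the hydrated sulfonic-acid resin phase where it is esterified, whereas the lipophilic half ester 3 passes into the octane and is thereby withdrawn from a second esterification.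

Step 2
Reactants: 3 18-(benzyloxy)-18-oxooctadecanoic acid; 4 decanoic acid
Product: 7 benzyl hexacosanoate, via nonyl radical 5 (not isolated), via 17-benzyloxy-17-oxoheptadecyl radical 6 (not isolated)
Conditions: undivided cell, smooth Pt anode/Pt cathode, constant current ca. 0.3 A cm−2, 4 (5 equiv), KOH (5 mol% of total CO2H, pre-mixed with 4), MeOH/light petroleum (b.p. 60–80 °C, stirred two-phase), 45–50 °C, periodic polarity reversal; stopped while still weakly acidic
Reagents that add atoms: none
Why: Mixed Kolbe electrolysis (anodic decarboxylative radical hetero-coupling): both carboxylates are oxidised by one electron at the platinum anode, lose CO2 and give the primary radicals 5 and 6 in high local concentration at the electrode surface, where they combine to form the C17–C18 bond, while protons are reduced to H2 at the cathode. This is the classical way to lengthen fatty acids with half esters of diacids, so only the pairing of partners is new. No ring is closed and no stereocentre is formed. The selectivity needed is cross- over homo-coupling and radical over cation (Hofer–Moest) pathway: the first is secured by the five-fold excess of cheap 4, so that nearly every radical 6 should meet a radical 5, the second by the unsubstituted primary radical carbons, smooth Pt, high current density and a weakly acidic, barely neutralised medium. The two symmetrical dimers carry no or two ester groups and should separate from the monoester 7 on silica or by crystallisation. The benzyl ester should survive because the carboxylate layer on the anode shields other groups from oxidation and the excess acid quenches cathodic methoxide as long as the solution is not allowed to turn alkaline, while the petroleum layer takes up the waxy product and keeps the anode clean.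

Compound list
1 | octadecanedioic acid | OC(=O)CCCCCCCCCCCCCCCCC(=O)O | starting material
2 | benzyl formate | O=COCc1ccccc1 | starting material
3 | 18-(benzyloxy)-18-oxooctadecanoic acid (benzyl hydrogen octadecanedioate) | OC(=O)CCCCCCCCCCCCCCCCC(=O)OCc1ccccc1 | intermediate
4 | decanoic acid | CCCCCCCCCC(=O)O | starting material
5 | nonyl radical | CCCCCCCC[CH2] | intermediate
6 | 17-(benzyloxy)-17-oxoheptadecyl radical | [CH2]CCCCCCCCCCCCCCCC(=O)OCc1ccccc1 | intermediate
7 | benzyl hexacosanoate | CCCCCCCCCCCCCCCCCCCCCCCCCC(=O)OCc1ccccc1 | target

Total steps: 2
Longest linear sequence: 2

Steps most likely to fail (the route holds only two steps, so both are ranked):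

1. Step 2. Several processes may lower the return:
- statistical pairing of the radicals (homo-coupling);
- coating and passivation of the anode by the waxy product;
- over-oxidation of the radicals to cations;
- exchange of the benzyl ester with methanol near the cathode.

The fallback replaces the anode by a polarity-differentiated nickel coupling and sets out from 3. Esterification with N-hydroxyphthalimide (DIC, cat. DMAP, CH2Cl2) should give the redox-active ester 1-benzyl 18-(1,3-dioxoisoindolin-2-yl) octadecanedioate F1. Commercial nonylmagnesium bromide and ZnCl2 (THF) should give dinonylzinc F2. Nickel-catalysed decarboxylative alkyl–alkyl (Negishi-type) coupling of F1 with F2 (NiCl2·glyme, 4,4'-di-tert-butyl-2,2'-bipyridine, THF/DMF, rt) forms the same C17–C18 bond without methanol or an anode. Cross-selectivity is built in here. The fallback comes back to the route at 7.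

2. Step 1. Two processes may spoil the selectivity: esterification of the second carboxyl group, and sluggish conversion because the long-chain diacid is poorly taken up by the resin. The fallback sets out from 1 and reaches the half ester from the other side. Exhaustive Fischer esterification (excess benzyl alcohol, cat. TsOH, toluene, Dean–Stark) should give dibenzyl octadecanedioate F3. Half-saponification with one equivalent of KOH in THF/benzyl alcohol should then precipitate potassium 18-(benzyloxy)-18-oxooctadecanoate F4, which thereby escapes a second hydrolysis. Acidification with dilute HCl comes back to the route at 3.

Further compounds
F1 | step 2 | 1-benzyl 18-(1,3-dioxoisoindolin-2-yl) octadecanedioate | O=C(CCCCCCCCCCCCCCCCC(=O)OCc1ccccc1)ON1C(=O)c2ccccc2C1=O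
F2 | step 2 | dinonylzinc | CCCCCCCCC[Zn]CCCCCCCCC
F3 | step 1 | dibenzyl octadecanedioate | O=C(CCCCCCCCCCCCCCCCC(=O)OCc1ccccc1)OCc1ccccc1
F4 | step 1 | potassium 18-(benzyloxy)-18-oxooctadecanoate | [K+].[O-]C(=O)CCCCCCCCCCCCCCCCC(=O)OCc1ccccc1
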